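## Retrosynthetic overview

1. Target ⇒ 7-O-allyl ether ⇒ 7-O-allyl-5,8-quinol. O7 is freed last with Pd(0), so no acid comes near the 4'-prenyl ether; O8 is methylated before that, while the 5-OH stays tied to C4=O by its hydrogen bond.
2. Key disconnection O1–C8a (closes ring C, the only ring made; rings A and B are bought). O5 and O8 sit para on ring A, so ring A is a hydroquinone in disguise. In its 2-acyl-1,4-benzoquinone form the CH carbon C8a, next to the acyl-bearing C4a, is electrophilic toward the enol oxygen (future O1) of a 2-methoxy-1,3-diketone.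
3. The quinone is unmasked anodically from a 4-allyloxy-2,5-dimethoxyphenyl diketone. O1 is thus placed on a C–H position of a 1,2,4-trioxygenated ring, and no regiodefined tetraoxygenated phenol is needed.
4. Diketone ⇒ aldol addition (C2–C3 bond) of an aryl methoxymethyl ketone to 4-prenyloxybenzaldehyde, then oxidation. The ketone ⇒ aryllithium (from 4-bromo-2,5-dimethoxybenzaldehyde by Baeyer–Villiger oxidation, allylation and Br–Li exchange) plus the N-methoxy-N-methylamide of methoxyacetic acid. This avoids Friedel–Crafts use of methoxyacetyl chloride, whose acylium ion loses CO.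

Key step: step 7

Remark: the target has no stereocentre (it is achiral), so the "single enantiomer" requirement needs no stereocontrol.

## Route

Step 1
Reactants: 1 4-bromo-2,5-dimethoxybenzaldehyde
Product: 3 4-bromo-2,5-dimethoxyphenol, via 4-bromo-2,5-dimethoxyphenyl formate 2 (not isolated)
Conditions: mCPBA, CH2Cl2, 0 °C → rt; then K2CO3 (cat.), MeOH, rt
Reagents that add atoms: mCPBA, O=C(OO)c1cccc(Cl)c1
Why: Baeyer–Villiger oxidation; the electron-rich ortho-methoxyaryl group migrates in preference to hydride, so the aldehyde becomes the aryl formate, and base-catalysed methanolysis then releases the phenol with bromine fixed para to it.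

Step 2
Reactants: 3 4-bromo-2,5-dimethoxyphenol
Product: 4 1-(allyloxy)-4-bromo-2,5-dimethoxybenzene
Conditions: allyl bromide, K2CO3, DMF, rt
Reagents that add atoms: allyl bromide, C=CCBr
Why: Williamson ether synthesis on the phenoxide; allyl is chosen for O7 because it should survive organolithium, enolate, anodic and methylation conditions and can be removed later by Pd(0) without acid.

Step 3
Reactants: 4 1-(allyloxy)-4-bromo-2,5-dimethoxybenzene; 5 N,2-dimethoxy-N-methylacetamide
Product: 7 1-[4-(allyloxy)-2,5-dimethoxyphenyl]-2-methoxyethan-1-one, via aryllithium 6 (not isolated)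
Conditions: n-BuLi, THF, −78 °C; then 5, −78 → 0 °C; aq. NH4Cl
Reagents that add atoms: none
Why: Bromine–lithium exchange at −78 °C should outrun any reaction of n-BuLi with the allyl ether, and the Weinreb ketone synthesis stops at the ketone; the acyl group is thereby fixed para to O-allyl with no regiochemical question.

Step 4
Reactants: 8 4-hydroxybenzaldehyde; 9 prenyl bromide (1-bromo-3-methylbut-2-ene)
Product: 10 4-[(3-methylbut-2-en-1-yl)oxy]benzaldehyde
Conditions: K2CO3, acetone, reflux
Reagents that add atoms: none
Why: Williamson ether synthesis; SN2 O-alkylation of the phenoxide at the primary allylic bromide.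

Step 5
Reactants: 7 1-[4-(allyloxy)-2,5-dimethoxyphenyl]-2-methoxyethan-1-one; 10 4-[(3-methylbut-2-en-1-yl)oxy]benzaldehyde
Product: 12 1-[4-(allyloxy)-2,5-dimethoxyphenyl]-3-hydroxy-2-methoxy-3-{4-[(3-methylbut-2-en-1-yl)oxy]phenyl}propan-1-one, via lithium enolate 11 (not isolated)
Conditions: LiHMDS, THF, −78 °C; then 10, −78 °C; aq. NH4Cl at −78 °C
Reagents that add atoms: none
Why: Aldol addition of the chelated lithium enolate of the α-methoxy ketone to a non-enolisable aldehyde, quenched cold to prevent retro-aldol; the two new stereocentres (C2, C3) are not controlled and need not be, since the racemic syn/anti mixture converges when both centres are erased in steps 6 and 7.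

Step 6
Reactants: 12 1-[4-(allyloxy)-2,5-dimethoxyphenyl]-3-hydroxy-2-methoxy-3-{4-[(3-methylbut-2-en-1-yl)oxy]phenyl}propan-1-one
Product: 13 1-[4-(allyloxy)-2,5-dimethoxyphenyl]-2-methoxy-3-{4-[(3-methylbut-2-en-1-yl)oxy]phenyl}propane-1,3-dione
Conditions: Dess–Martin periodinane, CH2Cl2, 0 °C → rt
Reagents that add atoms: none
Why: Dess–Martin oxidation of a β-hydroxy ketone to the 1,3-diketone under near-neutral conditions that should leave both alkenes and the electron-rich arene alone; the carbinol stereocentre disappears and C2 remains as a labile racemic centre.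

Step 7
Reactants: 13 1-[4-(allyloxy)-2,5-dimethoxyphenyl]-2-methoxy-3-{4-[(3-methylbut-2-en-1-yl)oxy]phenyl}propane-1,3-dione
Product: 16 7-(allyloxy)-5,8-dihydroxy-3-methoxy-4'-(prenyloxy)flavone, via acylquinone 14 (not isolated), via flavone-5,8-quinone 15 (not isolated)
Conditions: graphite anode, Pt cathode, divided cell, controlled potential just past the first anodic wave of 13 (expected near +1.3 V vs Ag/AgCl), LiClO4, MeCN/H2O 4:1, AcOH/NaOAc (pH ca. 4.5), Ar, 0 °C until 13 is consumed, then rt; then aq. Na2S2O4, EtOAc
Reagents that add atoms: water, O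
Why: Proposed new method: two-electron anodic oxidation of the 2,4,5-trialkoxyaryl ketone, with water adding ipso at the two methoxy-bearing carbons and both methyl groups leaving as methanol, should give acylquinone 14, as is known for anodic or cerium(IV) oxidative demethylation of 2,5-dimethoxyaryl ketones; the new element is ring closure by the enol oxygen of the 1,3-diketone, where the nearest precedent is closure by a phenol oxygen in oxidative xanthone syntheses. In 14 the ring CH next to the acyl-bearing carbon is β to both the acyl C=O and a quinone C=O, the position at which acylquinones take up nucleophiles, so the enol OH on the ring-B side should add there in a 6-endo-trig oxa-Michael step (O1–C8a), and tautomerisation of the adduct gives the aromatic 5,8-quinol with no further oxidant. No stereocentre is formed, and the racemic C2 centre of 13 becomes sp2. The step needs oxidation of ring A ahead of the enol, the prenyl alkene and ring B, which the lower potential expected for the trialkoxyarene and the un-ionised diketo form of 13 at pH below 5 should secure. It also needs closure at the CH carbon and not ipso at the methoxy-bearing carbon (the course phenols take with arene radical cations); in 20% water the radical cation should be captured by water before the sparsely populated enol intervenes, and at the quinone stage addition to a C=O carbon is only a reversible hemiketalisation whereas conjugate addition is made irreversible by aromatisation. Quinol 16 is oxidised more easily than 13, so part of it should go on to flavone-5,8-quinone 15 at the anode, and dithionite returns this to 16.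

Step 8
Reactants: 16 7-(allyloxy)-5,8-dihydroxy-3-methoxy-4'-(prenyloxy)flavone
Product: 17 7-(allyloxy)-5-hydroxy-3,8-dimethoxy-4'-(prenyloxy)flavone
Conditions: MeI (1.1 equiv), K2CO3 (1.1 equiv), degassed acetone, Ar, rt
Reagents that add atoms: iodomethane, CI
Why: Williamson O-methylation controlled by acidity; with one equivalent of weak base only the 8-OH should be ionised, because the 5-OH is held in a hydrogen bond to C4=O (the basis of classical partial methylation of 5,8-dihydroxyflavones), and exclusion of air prevents autoxidation of the quinol.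

Step 9
Reactants: 17 7-(allyloxy)-5-hydroxy-3,8-dimethoxy-4'-(prenyloxy)flavone
Product: 18 5,7-dihydroxy-3,8-dimethoxy-4'-(prenyloxy)flavone (target)
Conditions: Pd(PPh3)4 (cat.), morpholine, THF, rt
Reagents that add atoms: none
Why: Tsuji–Trost deallylation; Pd(0) should ionise the unsubstituted allyl aryl ether, whose 7-phenoxide is a good leaving group, far faster than the γ,γ-dimethylallyl (prenyl) ether, whose trisubstituted alkene binds Pd(0) poorly, and morpholine traps the π-allyl under neutral conditions that spare the prenyl ether and the 5-OH.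

## Compound list

1 | 4-bromo-2,5-dimethoxybenzaldehyde | COc1cc(Br)c(OC)cc1C=O | starting material
2 | 4-bromo-2,5-dimethoxyphenyl formate (not isolated) | COc1cc(Br)c(OC)cc1OC=O | intermediate
3 | 4-bromo-2,5-dimethoxyphenol | COc1cc(Br)c(OC)cc1O | intermediate
4 | 1-(allyloxy)-4-bromo-2,5-dimethoxybenzene | C=CCOc1cc(OC)c(Br)cc1OC | intermediate
5 | N,2-dimethoxy-N-methylacetamide | COCC(=O)N(C)OC | starting material
6 | [4-(allyloxy)-2,5-dimethoxyphenyl]lithium (not isolated) | [Li]c1cc(OC)c(OCC=C)cc1OC | intermediate
7 | 1-[4-(allyloxy)-2,5-dimethoxyphenyl]-2-methoxyethan-1-one | COCC(=O)c1cc(OC)c(OCC=C)cc1OC | intermediate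
8 | 4-hydroxybenzaldehyde | O=Cc1ccc(O)cc1 | starting material
9 | prenyl bromide (1-bromo-3-methylbut-2-ene) | CC(C)=CCBr | starting material
10 | 4-[(3-methylbut-2-en-1-yl)oxy]benzaldehyde | CC(C)=CCOc1ccc(C=O)cc1 | intermediate
11 | lithium (Z)-enolate of 7, chelated (not isolated; geometry of no consequence) | CO/C=C(\O[Li])c1cc(OC)c(OCC=C)cc1OC | intermediate
12 | 1-[4-(allyloxy)-2,5-dimethoxyphenyl]-3-hydroxy-2-methoxy-3-{4-[(3-methylbut-2-en-1-yl)oxy]phenyl}propan-1-one (racemic, syn/anti mixture) | COC(C(O)c1ccc(OCC=C(C)C)cc1)C(=O)c1cc(OC)c(OCC=C)cc1OC | intermediate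
13 | 1-[4-(allyloxy)-2,5-dimethoxyphenyl]-2-methoxy-3-{4-[(3-methylbut-2-en-1-yl)oxy]phenyl}propane-1,3-dione (racemic, enolisable) | COC(C(=O)c1ccc(OCC=C(C)C)cc1)C(=O)c1cc(OC)c(OCC=C)cc1OC | intermediate
14 | 1-[4-(allyloxy)-3,6-dioxocyclohexa-1,4-dien-1-yl]-2-methoxy-3-{4-[(3-methylbut-2-en-1-yl)oxy]phenyl}propane-1,3-dione (acylquinone, racemic, not isolated) | COC(C(=O)c1ccc(OCC=C(C)C)cc1)C(=O)C1=CC(=O)C(OCC=C)=CC1=O | intermediate
15 | 7-(allyloxy)-3-methoxy-2-{4-[(3-methylbut-2-en-1-yl)oxy]phenyl}-4H-chromene-4,5,8-trione (flavone-5,8-quinone, not isolated) | COC1=C(c2ccc(OCC=C(C)C)cc2)OC2=C(C1=O)C(=O)C=C(OCC=C)C2=O | intermediate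
16 | 7-(allyloxy)-5,8-dihydroxy-3-methoxy-2-{4-[(3-methylbut-2-en-1-yl)oxy]phenyl}-4H-chromen-4-one | COc1c(-c2ccc(OCC=C(C)C)cc2)oc2c(O)c(OCC=C)cc(O)c2c1=O | intermediate
17 | 7-(allyloxy)-5-hydroxy-3,8-dimethoxy-2-{4-[(3-methylbut-2-en-1-yl)oxy]phenyl}-4H-chromen-4-one | COc1c(-c2ccc(OCC=C(C)C)cc2)oc2c(OC)c(OCC=C)cc(O)c2c1=O | intermediate
18 | 5,7-dihydroxy-3,8-dimethoxy-2-{4-[(3-methylbut-2-en-1-yl)oxy]phenyl}-4H-chromen-4-one (achiral) | COc1c(-c2ccc(OCC=C(C)C)cc2)oc2c(OC)c(O)cc(O)c2c1=O | target

## Step count and risks

Total step count: 9. Longest linear sequence: 8 steps (1, 2, 3, 5, 6, 7, 8, 9).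

**Step 7 (new method).** What may go wrong: capture of the ring-A radical cation by the enol at the methoxy-bearing carbon (ipso closure with loss of methanol, leading to a ring-A isomer without O5), oxidation of the diketone enol itself, or hydration and decay of the acylquinone before it closes. The fallback uses known chemistry and puts the C8 oxygen in last by Elbs persulfate oxidation. It sets out from 10 and returns at 16.
- Purchased 2-methoxy-1-(2,4,6-trihydroxyphenyl)ethan-1-one F1 is allylated at its non-chelated 4-OH (allyl bromide, K2CO3, acetone) to 1-[4-(allyloxy)-2,6-dihydroxyphenyl]-2-methoxyethan-1-one F2.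
- Pinnick oxidation of 10 (NaClO2, NaH2PO4, 2-methyl-2-butene) gives 4-[(3-methylbut-2-en-1-yl)oxy]benzoic acid F3. 1-Chloro-N,N,2-trimethylprop-1-en-1-amine converts this, without HCl, into 4-[(3-methylbut-2-en-1-yl)oxy]benzoyl chloride F4.
- C-Aroylation of polylithiated F2 with F4 (excess LiHMDS, THF, −78 °C → rt; Baker–Venkataraman-type diketone synthesis) should give 1-[4-(allyloxy)-2,6-dihydroxyphenyl]-2-methoxy-3-{4-[(3-methylbut-2-en-1-yl)oxy]phenyl}propane-1,3-dione F5.
- Cyclodehydration in warm acetic acid (the two ortho hydroxyls are equivalent) should give 7-(allyloxy)-5-hydroxy-3-methoxy-4'-(prenyloxy)flavone F6.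
- Elbs oxidation (K2S2O8, aqueous KOH/pyridine, 0 °C → rt) attacks para to the 5-phenoxide, at C8, and should give potassium 7-(allyloxy)-5-hydroxy-3-methoxy-4'-(prenyloxy)flavon-8-yl sulfate F7. Short hydrolysis with dilute HCl/Na2SO3 then gives 16.

**Step 8.** What may go wrong: loss of site selectivity (methylation also at O5), or aerial oxidation of the quinol phenoxide to the flavone-5,8-quinone before it is alkylated. The fallback sets out from 16 and returns at 17 with no new compound (F0). It abandons the phenoxide: the un-ionised 8-OH is methylated with ethereal diazomethane (or trimethylsilyldiazomethane in MeOH/toluene). A diazoalkane is alkylating only after protonation by a free phenol, so the hydrogen-bonded 5-OH should stay untouched, and without base the quinol is not prone to autoxidation.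

**Step 9.** What may go wrong: competing ionisation of the 4'-prenyl ether by Pd(0) (loss of the prenyl group), or sluggish allyl transfer from the chelated flavone. The fallback sets out from 17 and returns at 18. The allyl ether is isomerised with a cationic iridium(I) hydride catalyst ([Ir(cod)(PMePh2)2]PF6 activated with H2, THF, rt), which should not move the trisubstituted prenyl alkene, to 5-hydroxy-3,8-dimethoxy-7-[(E)-prop-1-en-1-yloxy]-4'-(prenyloxy)flavone F8. The enol ether is then hydrolysed under conditions too mild for the prenyl ether (HgCl2/HgO, aqueous acetone, rt, or very dilute HCl in aqueous acetone) to give 18.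

## Further compounds

F1 | step 7 | 2-methoxy-1-(2,4,6-trihydroxyphenyl)ethan-1-one (purchased) | COCC(=O)c1c(O)cc(O)cc1O
F2 | step 7 | 1-[4-(allyloxy)-2,6-dihydroxyphenyl]-2-methoxyethan-1-one | COCC(=O)c1c(O)cc(OCC=C)cc1O
F3 | step 7 | 4-[(3-methylbut-2-en-1-yl)oxy]benzoic acid | CC(C)=CCOc1ccc(C(=O)O)cc1
F4 | step 7 | 4-[(3-methylbut-2-en-1-yl)oxy]benzoyl chloride | CC(C)=CCOc1ccc(C(Cl)=O)cc1
F5 | step 7 | 1-[4-(allyloxy)-2,6-dihydroxyphenyl]-2-methoxy-3-{4-[(3-methylbut-2-en-1-yl)oxy]phenyl}propane-1,3-dione (racemic, enolisable) | COC(C(=O)c1ccc(OCC=C(C)C)cc1)C(=O)c1c(O)cc(OCC=C)cc1O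
F6 | step 7 | 7-(allyloxy)-5-hydroxy-3-methoxy-2-{4-[(3-methylbut-2-en-1-yl)oxy]phenyl}-4H-chromen-4-one | COc1c(-c2ccc(OCC=C(C)C)cc2)oc2cc(OCC=C)cc(O)c2c1=O
F7 | step 7 | potassium 7-(allyloxy)-5-hydroxy-3-methoxy-2-{4-[(3-methylbut-2-en-1-yl)oxy]phenyl}-4-oxo-4H-chromen-8-yl sulfate | COc1c(-c2ccc(OCC=C(C)C)cc2)oc2c(OS(=O)(=O)[O-])c(OCC=C)cc(O)c2c1=O.[K+]
F0 | step 8 | none | none
F8 | step 9 | 5-hydroxy-3,8-dimethoxy-2-{4-[(3-methylbut-2-en-1-yl)oxy]phenyl}-7-[(E)-prop-1-en-1-yloxy]-4H-chromen-4-one | COc1c(-c2ccc(OCC=C(C)C)cc2)oc2c(OC)c(O/C=C/C)cc(O)c2c1=O
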